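Retrosynthetic overview
1. GA55 ⇐ its 7-methyl ester (thiolate demethylation) ⇐ ring D closed last by a C13 ketyl/C16 alkyne cyclisation ⇐ 1β,3β-diol 19,10-lactone ⇐ 3-keto-Δ1(10) 19-ester: β-epoxidation of C1=C10 with capture at C10 by the α-19-ester gives the lactone and the 1β-OH, and a reduction steered by the 1β-OH gives the 3β-OH.
2. Ring A (key step): the 3-keto-Δ1(10) 19-ester ⇐ a seven-membered ring C1–C2–C3–C19–C4–C5–C10 ⇐ a diene C5=C10–C1=C2 held on ring B plus a 2-oxidoallyl cation C3–C19–C4 made from a trichloromethyl ketone; Favorskii contraction expels the ring carbonyl C19 as the carboxylate on C4 and joins C3 to C4.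
3. Enabling feature: in ring A the carboxyl carbon C19 sits on C4, between the oxygenated C3 and the ring-fusion carbon C5. C2–C3–C4(C19)–C5 with C1 and C10 is therefore the contraction product of a cyclohept-4-enone whose carbonyl is C19, and the C1=C10 alkene left by the cycloaddition is what the lactone and the 1β-OH need.
4. Rings B and C: the diene ⇐ a C10 ketone ⇐ Claisen rearrangement from the 10β-oxygen (sets quaternary C8) ⇐ Birch dearomatisation of the anisole ring (becomes ring C) of an indanone acid ⇐ Friedel–Crafts closure of ring B ⇐ catalytic asymmetric conjugate arylation (sets C6).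
5. Order of ring formation: B (on the arene) → C (dearomatisation) → seven-membered ring → A (ring contraction) → lactone → D.

Key step: step 15

Remark: locants C1 to C19 and the α/β face labels in names and comments are those of the gibberellane skeleton of the target (C7 = carboxyl carbon on C6, C18 = methyl on C4, C19 = lactone carbonyl; the lactone lies on the α-face).

Step 1
Reactants: 1 3-methoxyphenylboronic acid; 2 di-tert-butyl fumarate
Product: 3 di-tert-butyl (S)-2-(3-methoxyphenyl)butanedioate
Conditions: [RhCl(C2H4)2]2 (2.5 mol %), chiral 2,5-diphenylbicyclo[2.2.2]octa-2,5-diene ligand (the enantiomer that gives the S product), KOH (aq), 1,4-dioxane, 40 °C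
Reagents that add atoms: none
Why: The rhodium-catalysed asymmetric conjugate addition of the arylboronic acid to the fumarate (Hayashi–Miyaura reaction) should create the future C6 stereocentre under ligand control, the bulky tert-butyl esters helping the enantioselectivity.

Step 2
Reactants: 3 di-tert-butyl (S)-2-(3-methoxyphenyl)butanedioate
Product: 5 (S)-6-methoxy-3-oxo-2,3-dihydro-1H-indene-1-carboxylic acid, via diacid 4 (not isolated)
Conditions: P2O5 in MeSO3H (1:10), 50 °C; then ice water
Reagents that add atoms: none
Why: The acid should remove both tert-butyl groups as isobutene, after which the CH2CO2H arm closes ring B by intramolecular Friedel–Crafts acylation para to the methoxy group (five-membered closure; the other carboxyl cannot cyclise), without touching the stereocentre.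

Step 3
Reactants: 5 (S)-6-methoxy-3-oxo-2,3-dihydro-1H-indene-1-carboxylic acid
Product: 6 (1S,3R)-3-hydroxy-6-methoxy-2,3-dihydro-1H-indene-1-carboxylic acid (OH and CO2H cis)
Conditions: NaBH4, NaOH (1 equiv), MeOH/H2O, 0 °C; acidified to pH 4 at 0 °C
Reagents that add atoms: none
Why: Borohydride reduction of the indanone as its carboxylate salt should deliver hydride to the face opposite the C6 carboxylate, so that the new 10-hydroxyl is cis (β) to it and can later carry the Claisen rearrangement to the β-face of C8.

Step 4
Reactants: 6 (1S,3R)-3-hydroxy-6-methoxy-2,3-dihydro-1H-indene-1-carboxylic acid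
Product: 8 methyl (1S,3R)-3-hydroxy-6-methoxy-2,3,4,7-tetrahydro-1H-indene-1-carboxylate, via dienol acid 7 (not isolated)
Conditions: Li, NH3 (l), THF, t-BuOH, −78 °C; NH4Cl; NH3 evaporated; then MeI, DMF, 0 → 23 °C
Reagents that add atoms: iodomethane CI
Why: Birch reduction should dearomatise the anisole ring of the dianion (alkoxide and carboxylate resist hydrogenolysis and reduction) to the 1,4-diene with the donor groups on sp2 carbons, which leaves the C12=C13 enol ether and the tetrasubstituted C8=C9 alkene, and the carboxylate is then methylated by SN2 reaction under non-acidic conditions that spare the enol ether.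

Step 5
Reactants: 8 methyl (1S,3R)-3-hydroxy-6-methoxy-2,3,4,7-tetrahydro-1H-indene-1-carboxylate
Product: 9 methyl (1S,3R)-6,6-(ethylenedioxy)-3-hydroxy-2,3,4,5,6,7-hexahydro-1H-indene-1-carboxylate
Conditions: HOCH2CH2OH, pyridinium p-toluenesulfonate (5 mol %), CH2Cl2, 0 → 23 °C
Reagents that add atoms: ethane-1,2-diol OCCO
Why: Acid-catalysed exchange of the methyl enol ether with the diol through the C13 oxocarbenium ion (ketalisation) should mask the future C13 ketone under conditions too mild to ionise the allylic alcohol or move the C8=C9 alkene.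

Step 6
Reactants: 9 methyl (1S,3R)-6,6-(ethylenedioxy)-3-hydroxy-2,3,4,5,6,7-hexahydro-1H-indene-1-carboxylate
Product: 10 methyl (1S,3R)-6,6-(ethylenedioxy)-3-(vinyloxy)-2,3,4,5,6,7-hexahydro-1H-indene-1-carboxylate
Conditions: butyl vinyl ether (solvent), Pd(OCOCF3)2 (5 mol %), 4,7-diphenyl-1,10-phenanthroline (5 mol %), Et3N, 75 °C
Reagents that add atoms: butyl vinyl ether C=COCCCC
Why: Palladium-catalysed transfer vinylation of the secondary allylic alcohol with the vinyl ether should give the allyl vinyl ether needed for the rearrangement without acid.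

Step 7
Reactants: 10 methyl (1S,3R)-6,6-(ethylenedioxy)-3-(vinyloxy)-2,3,4,5,6,7-hexahydro-1H-indene-1-carboxylate
Product: 11 methyl (1S)-6,6-(ethylenedioxy)-7a-(2-oxoethyl)-2,4,5,6,7,7a-hexahydro-1H-indene-1-carboxylate (CH2CHO on C7a cis to the ester; gibberellane C8 quaternary; C9=C10 alkene)
Conditions: xylenes, 2,6-di-tert-butyl-4-methylphenol (cat.), 160 °C, sealed tube
Reagents that add atoms: none
Why: The Claisen rearrangement ([3,3]-sigmatropic and suprafacial) should move the two-carbon chain from the 10β-oxygen to the β-face of C8, so that the configuration of C10 is transferred to the new quaternary centre C8 (chain cis to the C6 ester) while the alkene shifts to C9=C10.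

Step 8
Reactants: 11 aldehyde (6β-CO2Me; 8β-CH2CHO; C9=C10; C13 dioxolane)
Product: 12 methyl (1S)-6,6-(ethylenedioxy)-7a-(prop-2-yn-1-yl)-2,4,5,6,7,7a-hexahydro-1H-indene-1-carboxylate (propargyl cis to the ester)
Conditions: dimethyl (1-diazo-2-oxopropyl)phosphonate, K2CO3, MeOH, 0 → 23 °C
Reagents that add atoms: dimethyl (1-diazo-2-oxopropyl)phosphonate CC(=O)C(=[N+]=[N-])P(=O)(OC)OC
Why: The Ohira–Bestmann variant of the Seyferth–Gilbert homologation should convert the aldehyde into the terminal alkyne (C16≡C17) under carbonate conditions that should not epimerise C6.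

Step 9
Reactants: 12 alkyne (6β-CO2Me; 8β-propargyl; C9=C10; C13 dioxolane)
Product: 13 epoxide of 12 (9α,10α; epoxide oxygen on the face opposite the propargyl group)
Conditions: mCPBA, NaHCO3, CH2Cl2, 0 °C
Reagents that add atoms: 3-chloroperoxybenzoic acid OOC(=O)c1cccc(Cl)c1
Why: Prilezhaev epoxidation of the only alkene should occur on the α-face, opposite the angular propargyl group and the C6 ester, the alkyne being far less reactive towards the peracid.

Step 10
Reactants: 13 epoxide (9α,10α)
Product: 14 methyl 6,6-(ethylenedioxy)-3-oxo-7a-(prop-2-yn-1-yl)octahydro-1H-indene-1-carboxylate (C10 ketone; cis ring fusion; ester; propargyl and 9-H all β)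
Conditions: BF3·OEt2 (0.2 equiv), CH2Cl2, −78 °C; Et3N; then DBU (0.2 equiv), CH2Cl2, 23 °C
Reagents that add atoms: none
Why: In the Meinwald rearrangement the Lewis acid should open the epoxide at tertiary C9 and the β-hydrogen on C10 then shifts suprafacially to C9, which gives the C10 ketone with the 9β-hydrogen (cis ring fusion), the epimer that base equilibration also favours.

Step 11
Reactants: 14 C10 ketone
Product: 15 C5=C10 enol triflate of 14 (10-OSO2CF3)
Conditions: LiN(SiMe3)2 (2.1 equiv), THF, −78 °C; PhNTf2 (1.1 equiv), −78 → 0 °C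
Reagents that add atoms: N-phenylbis(trifluoromethanesulfonimide) O=S(=O)(N(c1ccccc1)S(=O)(=O)C(F)(F)F)C(F)(F)F
Why: Kinetic deprotonation at the less hindered C5 methylene (one equivalent of base is taken up by the alkyne C–H) and O-sulfonylation of the enolate should give the C5=C10 enol triflate regioselectively.

Step 12
Reactants: 15 enol triflate
Product: 16 diene (ring B cyclopentene C5=C10 bearing vinyl C1=C2 on C10; 6β-CO2Me; 8β-propargyl; 9β-H; C13 dioxolane)
Conditions: CH2=CHSnBu3, Pd(PPh3)4 (5 mol %), LiCl, THF, 65 °C
Reagents that add atoms: tributyl(vinyl)stannane C=C[Sn](CCCC)(CCCC)CCCC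
Why: Stille coupling of the enol triflate with the vinylstannane should install C1 and C2 and give the 1-vinylcyclopentene diene C5=C10–C1=C2, the terminal alkyne being inert in the absence of copper and amine.

Step 13
Reactants: 17 (tert-butyldimethylsilyloxy)acetaldehyde
Product: 18 3-(tert-butyldimethylsilyloxy)-1,1,1-trichloropropan-2-ol (racemic)
Conditions: CHCl3 (solvent), DBU (1 equiv), 0 → 23 °C
Reagents that add atoms: chloroform ClC(Cl)Cl
Why: Base-mediated addition of the trichloromethyl anion from chloroform to the aldehyde (1,2-addition) should give the trichloromethyl carbinol.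

Step 14
Reactants: 18 3-(tert-butyldimethylsilyloxy)-1,1,1-trichloropropan-2-ol
Product: 19 3-(tert-butyldimethylsilyloxy)-1,1,1-trichloropropan-2-one
Conditions: Dess–Martin periodinane, NaHCO3, CH2Cl2, 23 °C
Reagents that add atoms: none
Why: Dess–Martin oxidation of the secondary alcohol should give the trichloromethyl ketone under neutral conditions that avoid haloform cleavage.

Step 15
Reactants: 16 diene; 19 3-(tert-butyldimethylsilyloxy)-1,1,1-trichloropropan-2-one
Product: 23 tricyclic keto diester (ring A: C1=C10; 3-oxo; 4β-methyl; 4α-CO2Me; 5β-H), via dichlorocycloheptenone 20 (not isolated), via silyl enol ether 21 (not isolated), via keto ester enolate 22 (not isolated)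
Conditions: Et3N, LiClO4 (3 M in Et2O), 0 → 23 °C; aqueous wash and solvent exchange without purification; then NaOMe (3.0 equiv), MeOH, 0 °C; then MeI, 0 → 23 °C; aqueous NH4Cl
Reagents that add atoms: sodium methoxide [Na+].[O-]C; iodomethane CI
Why: Proposed new method: Et3N enolises 19 at C3 and LiClO4-assisted loss of chloride should give a siloxy-substituted 1,1-dichloro-2-oxidoallyl cation (C3–C19–C4) that adds across diene 16 in a stepwise [4+3] sense, the free CH2 terminus C2 bonding first to the oxocarbenium-like CH(OSi) terminus C3 and the chloro-enolate carbon C4 then closing the seven-membered ring (C1, C2, C3, C19, C4, C5, C10) by recombination with the allyl cation at C5 from the α-face, anti to the C6 ester, which sets C5. Methoxide then starts a Favorskii rearrangement of the 2,2-dichloroketone 20: only C3 carries an α-hydrogen, so the cyclopropanone (three-membered closure C3–C4 by internal displacement of chloride from the enolate) keeps one chlorine on C4, and its methoxide adduct should break the C19–C3 bond with loss of that chloride, the only good leaving group, which leaves the former ring carbonyl C19 as the methyl ester on C4 and contracts the seven-membered ring to ring A as the C3 silyl enol ether 21 (a semibenzilic shift followed by loss of HCl would end at the same compound). Methoxide cleaves the silyl enol ether to the keto ester enolate 22, and MeI should alkylate C4 on the β-face, anti to the C5–C6 bond of ring B, which sets the quaternary centre with the ester α. The closest known reactions are the [4+3] cycloadditions of 1,3-dienes with chloro- or alkoxy-substituted 2-oxidoallyl cations made from polychloroketones and amine bases, the cycloaddition/quasi-Favorskii sequence used as a Diels–Alder surrogate, and the Favorskii contraction of 2,2-dichlorocycloalkanones to cycloalk-1-enecarboxylates. The step needs the right orientation of the first bond, seven- rather than five-membered closure, fragmentation towards C4 and C- rather than O-methylation, and these rest on the unhindered diene terminus, the s-cis-capable 1-vinylcyclopentene, the single α-hydrogen opposite the CCl2 group and the hydrogen-bonding solvent.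

Step 16
Reactants: 23 tricyclic keto diester
Product: 25 keto hydroxy lactone (19,10-lactone on the α-face; 1β-OH; 3-oxo; 7-methyl ester; C13 dioxolane; 8β-propargyl), via epoxide 24 (not isolated)
Conditions: mCPBA, NaHCO3, CH2Cl2, 0 °C; then camphorsulfonic acid (0.2 equiv), CH2Cl2, 0 → 23 °C; aqueous NaHCO3
Reagents that add atoms: 3-chloroperoxybenzoic acid OOC(=O)c1cccc(Cl)c1; water O
Why: Prilezhaev epoxidation of the trisubstituted C1=C10 alkene should occur on the β-face because the axial 19-ester and ring C shield the α-face, and the acid then lets the 19-ester carbonyl open the epoxide at tertiary C10 with inversion (neighbouring-group participation, five-membered lactone closure, trans-diaxial opening), which gives the α-lactone and the 1β-hydroxyl, only the β-epoxide being within reach of the α-ester.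

Step 17
Reactants: 25 keto hydroxy lactone
Product: 26 diol lactone (1β,3β-diol; 19,10-lactone; 7-methyl ester; C13 dioxolane; 8β-propargyl)
Conditions: Et2BOMe, THF/MeOH (4:1), −78 °C; NaBH4; AcOH quench; MeOH co-evaporation
Reagents that add atoms: none
Why: In the Narasaka–Prasad reduction the diethylboron chelate that links the axial 1β-oxygen to the C3 carbonyl oxygen holds that oxygen on the β-face, so external borohydride should add from the α-side and give the syn (1,3-diaxial) diol, that is the 3β-hydroxyl.

Step 18
Reactants: 26 diol lactone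
Product: 27 C13 ketone (1β,3β-diol; 19,10-lactone; 7-methyl ester; 8β-propargyl)
Conditions: 1 M HCl (aq), THF, 23 °C
Reagents that add atoms: water O
Why: Acid hydrolysis of the dioxolane should free the C13 ketone, while the bridged lactone, the methyl ester and the diol are stable to dilute acid at room temperature.

Step 19
Reactants: 27 C13 ketone
Product: 28 GA55 7-methyl ester
Conditions: SmI2 (4 equiv), HMPA, t-BuOH, THF, 0 → 23 °C
Reagents that add atoms: none
Why: Divalent samarium should reduce the C13 ketone to a ketyl radical that cyclises 5-exo-dig onto the alkyne (ketyl–alkyne radical cyclisation), closing ring D and giving the bridgehead 13-hydroxyl and the exocyclic methylene, the configuration of C13 being fixed by the β-propargyl tether on C8.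

Step 20
Reactants: 28 GA55 7-methyl ester
Product: 29 GA55 (1β,3β,13-trihydroxy gibberellin 19,10-lactone bearing the free 7-carboxylic acid and the 16(17)-methylene)
Conditions: n-PrSLi, HMPA, 23 °C; then 1 M HCl to pH 3
Reagents that add atoms: none
Why: The thiolate should cleave the methyl ester by SN2 attack at the O-methyl group, which spares the hindered bridged lactone and avoids the hydroxide conditions that would open the lactone or epimerise C3 by retro-aldol reaction.

Compound list
1 | 3-methoxyphenylboronic acid | OB(O)c1cccc(OC)c1 | starting material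
2 | di-tert-butyl fumarate | CC(C)(C)OC(=O)/C=C/C(=O)OC(C)(C)C | starting material
3 | di-tert-butyl (S)-2-(3-methoxyphenyl)butanedioate | CC(C)(C)OC(=O)C[C@@H](c1cccc(OC)c1)C(=O)OC(C)(C)C | intermediate
4 | (S)-2-(3-methoxyphenyl)butanedioic acid (not isolated) | OC(=O)C[C@@H](c1cccc(OC)c1)C(=O)O | intermediate
5 | (S)-6-methoxy-3-oxo-2,3-dihydro-1H-indene-1-carboxylic acid | O=C(O)[C@H]1CC(=O)c2ccc(OC)cc21 | intermediate
6 | (1S,3R)-3-hydroxy-6-methoxy-2,3-dihydro-1H-indene-1-carboxylic acid (cis) | O=C(O)[C@H]1C[C@@H](O)c2ccc(OC)cc21 | intermediate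
7 | (1S,3R)-3-hydroxy-6-methoxy-2,3,4,7-tetrahydro-1H-indene-1-carboxylic acid (not isolated) | O=C(O)[C@H]1C[C@@H](O)C2=C1CC(OC)=CC2 | intermediate
8 | methyl (1S,3R)-3-hydroxy-6-methoxy-2,3,4,7-tetrahydro-1H-indene-1-carboxylate | COC(=O)[C@H]1C[C@@H](O)C2=C1CC(OC)=CC2 | intermediate
9 | methyl (1S,3R)-6,6-(ethylenedioxy)-3-hydroxy-2,3,4,5,6,7-hexahydro-1H-indene-1-carboxylate | COC(=O)[C@H]1C[C@@H](O)C2=C1CC3(CC2)OCCO3 | intermediate
10 | methyl (1S,3R)-6,6-(ethylenedioxy)-3-(vinyloxy)-2,3,4,5,6,7-hexahydro-1H-indene-1-carboxylate | COC(=O)[C@H]1C[C@@H](OC=C)C2=C1CC3(CC2)OCCO3 | intermediate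
11 | methyl (1S)-6,6-(ethylenedioxy)-7a-(2-oxoethyl)-2,4,5,6,7,7a-hexahydro-1H-indene-1-carboxylate, CH2CHO cis to the ester | COC(=O)[C@H]1CC=C2CCC3(OCCO3)C[C@]12CC=O | intermediate
12 | methyl (1S)-6,6-(ethylenedioxy)-7a-(prop-2-yn-1-yl)-2,4,5,6,7,7a-hexahydro-1H-indene-1-carboxylate, propargyl cis to the ester | COC(=O)[C@H]1CC=C2CCC3(OCCO3)C[C@]12CC#C | intermediate
13 | epoxide of 12 (9α,10α; oxygen opposite the propargyl group) | COC(=O)[C@H]1C[C@@H]2O[C@@]23CCC4(OCCO4)C[C@]13CC#C | intermediate
14 | methyl 6,6-(ethylenedioxy)-3-oxo-7a-(prop-2-yn-1-yl)octahydro-1H-indene-1-carboxylate, cis ring fusion, ester, propargyl and 9-H all β | COC(=O)[C@H]1CC(=O)[C@@H]2CCC3(OCCO3)C[C@]12CC#C | intermediate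
15 | C5=C10 enol triflate of 14 | COC(=O)[C@H]1C=C(OS(=O)(=O)C(F)(F)F)[C@@H]2CCC3(OCCO3)C[C@]12CC#C | intermediate
16 | diene: ring B cyclopentene C5=C10 with vinyl (C1=C2) on C10, 6β-CO2Me, 8β-propargyl, 9β-H, C13 dioxolane | COC(=O)[C@H]1C=C(C=C)[C@@H]2CCC3(OCCO3)C[C@]12CC#C | intermediate
17 | (tert-butyldimethylsilyloxy)acetaldehyde | CC(C)(C)[Si](C)(C)OCC=O | starting material
18 | 3-(tert-butyldimethylsilyloxy)-1,1,1-trichloropropan-2-ol (racemic) | CC(C)(C)[Si](C)(C)OCC(O)C(Cl)(Cl)Cl | intermediate
19 | 3-(tert-butyldimethylsilyloxy)-1,1,1-trichloropropan-2-one | CC(C)(C)[Si](C)(C)OCC(=O)C(Cl)(Cl)Cl | intermediate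
20 | ring-B-fused 2,2-dichloro-7-(silyloxy)cyclohept-4-enone (ring C1, C2, C3, C19, C4, C5, C10; C19 ketone, C4 Cl2, C3 OTBS as epimers, 5β-H; not isolated) | COC(=O)[C@H]1[C@H]2C(=CCC(O[Si](C)(C)C(C)(C)C)C(=O)C2(Cl)Cl)[C@@H]3CCC4(OCCO4)C[C@]13CC#C | intermediate
21 | ring A silyl enol ether: C1=C10, C3(OTBS)=C4(CO2Me), 5β-H (not isolated) | COC(=O)[C@H]1[C@H]2C(=CCC(O[Si](C)(C)C(C)(C)C)=C2C(=O)OC)[C@@H]3CCC4(OCCO4)C[C@]13CC#C | intermediate
22 | ring A β-keto ester (3-oxo, 4-CO2Me), present as its sodium enolate and drawn as the neutral enol (not isolated) | COC(=O)[C@H]1[C@H]2C(=CCC(O)=C2C(=O)OC)[C@@H]3CCC4(OCCO4)C[C@]13CC#C | intermediate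
23 | tricyclic keto diester: ring A C1=C10, 3-oxo, 4β-methyl, 4α-CO2Me, 5β-H; 6β-CO2Me; 8β-propargyl; C13 dioxolane | COC(=O)[C@H]1[C@H]2C(=CCC(=O)[C@@]2(C)C(=O)OC)[C@@H]3CCC4(OCCO4)C[C@]13CC#C | intermediate
24 | β-epoxide of 23 across C1–C10 (not isolated) | COC(=O)[C@H]1[C@H]2[C@@]5(O[C@@H]5CC(=O)[C@@]2(C)C(=O)OC)[C@@H]3CCC4(OCCO4)C[C@]13CC#C | intermediate
25 | keto hydroxy lactone: 19,10-lactone (α), 1β-OH, 3-oxo, 7-methyl ester, C13 dioxolane, 8β-propargyl | C#CC[C@]23CC4(OCCO4)CC[C@H]2[C@@]12OC(=O)[C@@](C)([C@H]1[C@@H]3C(=O)OC)C(=O)C[C@H]2O | intermediate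
26 | diol lactone: 1β,3β-diol, 19,10-lactone, 7-methyl ester, C13 dioxolane, 8β-propargyl | C#CC[C@]23CC4(OCCO4)CC[C@H]2[C@@]12OC(=O)[C@@](C)([C@H]1[C@@H]3C(=O)OC)[C@@H](O)C[C@H]2O | intermediate
27 | C13 ketone: 1β,3β-diol, 19,10-lactone, 7-methyl ester, 8β-propargyl | C#CC[C@]23CC(=O)CC[C@H]2[C@@]12OC(=O)[C@@](C)([C@H]1[C@@H]3C(=O)OC)[C@@H](O)C[C@H]2O | intermediate
28 | GA55 7-methyl ester | C=C1C[C@]23C[C@@]1(O)CC[C@H]2[C@@]12OC(=O)[C@@](C)([C@H]1[C@@H]3C(=O)OC)[C@@H](O)C[C@H]2O | intermediate
29 | GA55 (1β,3β,13-trihydroxy gibberellin 19,10-lactone bearing the free 7-carboxylic acid and the 16(17)-methylene) | C=C1C[C@]23C[C@@]1(O)CC[C@H]2[C@@]12OC(=O)[C@@](C)([C@H]1[C@@H]3C(=O)O)[C@@H](O)C[C@H]2O | target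

Total step count: 20. Longest linear sequence: 18 steps (steps 1 to 12 and 15 to 20; steps 13 and 14 make the side component 19).

Steps most likely to fail

Step 15 (proposed new method). The first C–C bond may form with the opposite orientation. The zwitterion may close a five-membered ring at C1 instead of the seven-membered ring at C5. The trichloromethyl ketone may be lost by haloform-type cleavage before it ionises. Methylation may also go to oxygen or to the α-face, and any methoxide left over may move the C1=C10 alkene into conjugation or open the non-enolisable β-keto ester by retro-Claisen cleavage. The fallback keeps the ring contraction but uses only known reaction types, and introduces the C3 oxygen after the contraction. It sets out from 16 and comes back to the route at 23. Diene 16 is combined with the parent 1,1-dichloro-2-oxidoallyl cation from commercial 1,1,1-trichloropropan-2-one (Et3N, LiClO4, Et2O). Its unsubstituted CH2 terminus should bond first to the unhindered C2, and the ring-B-fused 2,2-dichlorocyclohept-4-enone F1 is isolated. Favorskii contraction with NaOMe in MeOH should give the cyclohexa-1(10),3-diene ester F2, with the C19 methyl ester on C4. The electron-poor C3=C4 bond is epoxidised nucleophilically with t-BuOOLi in THF to the 3,4-epoxy ester F3. SmI2 in THF/MeOH opens the epoxy ester at C4 to the 3-hydroxy ester F4, and Dess–Martin oxidation gives the keto ester 22 in its neutral form. Methylation of 22 with K2CO3 and MeI in acetone, which keeps alkoxide out of the flask, should then give 23.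

Step 16. The peracid may attack the α-face, or the β,γ-epoxy ketone may open by enolisation to the γ-hydroxy enone before the ester captures C10. The dioxolane may also be lost under the acid. The fallback replaces epoxidation by halolactonisation and enone chemistry, sets out from 23 and comes back at 25. Iodolactonisation through the 19-methyl ester (iodine, MeCN, 0 °C) should add the ester oxygen to C10 from the α-face and iodine to C1 from the β-face, with loss of iodomethane, to give the iodolactone F5. DBU removes HI by E1cB elimination to give the 3-oxo-1-ene lactone F6. Weitz–Scheffer epoxidation (t-BuOOH, DBU) on the β-face, the α-face being closed by the lactone bridge, should give the 1β,2β-epoxy ketone F7. Reductive opening at C2 with Na[PhSeB(OEt)3] in EtOH/AcOH then gives the 1β-hydroxy ketone 25.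

Step 10. A substituent of the neighbouring quaternary C8 may migrate to the C9 cation (Wagner–Meerwein shift) instead of the hydrogen from C10, and the Lewis acid may remove the dioxolane. The fallback brings in the C10 oxygen by hydroboration before the alkyne is made. It sets out from aldehyde 11 and comes back at 14. BH3·THF followed by NaOH/H2O2 reduces the aldehyde and hydrates the C9=C10 alkene at C10 from the α-face to give the diol F8. Dess–Martin oxidation of both hydroxyls gives the keto aldehyde F9. Ohira–Bestmann homologation of the aldehyde (K2CO3, MeOH) should then give the alkyne and at the same time equilibrate C9 to the cis ring fusion of 14.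

Further compounds
F1 | step 15 | ring-B-fused 2,2-dichlorocyclohept-4-enone (ring C1, C2, C3, C19, C4, C5, C10; C19 ketone, C4 Cl2, 5β-H) | COC(=O)[C@H]1[C@H]2C(=CCCC(=O)C2(Cl)Cl)[C@@H]3CCC4(OCCO4)C[C@]13CC#C
F2 | step 15 | ring A cyclohexa-1(10),3-diene with the C19 methyl ester on C4 | COC(=O)[C@H]1[C@H]2C(=CCC=C2C(=O)OC)[C@@H]3CCC4(OCCO4)C[C@]13CC#C
F3 | step 15 | 3β,4β-epoxy ester of F2 | COC(=O)[C@H]1[C@H]2C(=CC[C@@H]5O[C@]25C(=O)OC)[C@@H]3CCC4(OCCO4)C[C@]13CC#C
F4 | step 15 | 3β-hydroxy ester (C4 epimers) | COC(=O)[C@H]1[C@H]2C(=CC[C@H](O)C2C(=O)OC)[C@@H]3CCC4(OCCO4)C[C@]13CC#C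
F5 | step 16 | 1β-iodo-3-oxo-19,10-lactone | C#CC[C@]23CC4(OCCO4)CC[C@H]2[C@@]12OC(=O)[C@@](C)([C@H]1[C@@H]3C(=O)OC)C(=O)C[C@H]2I
F6 | step 16 | 3-oxo-1-ene-19,10-lactone | C#CC[C@]23CC4(OCCO4)CC[C@H]2[C@@]12OC(=O)[C@@](C)([C@H]1[C@@H]3C(=O)OC)C(=O)C=C2
F7 | step 16 | 1β,2β-epoxy-3-oxo-19,10-lactone | C#CC[C@]23CC4(OCCO4)CC[C@H]2[C@@]12OC(=O)[C@@](C)([C@H]1[C@@H]3C(=O)OC)C(=O)[C@H]5O[C@H]52
F8 | step 10 | diol: 10α-OH, 9α-H, 8β-CH2CH2OH, 6β-CO2Me, C13 dioxolane | COC(=O)[C@H]1C[C@H](O)[C@H]2CCC3(OCCO3)C[C@]12CCO
F9 | step 10 | keto aldehyde: C10 ketone, 9α-H, 8β-CH2CHO | COC(=O)[C@H]1CC(=O)[C@H]2CCC3(OCCO3)C[C@]12CC=O
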